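# Proposed total synthesis of CNP0150579.2 (21)

## The problem

1. The target 21 is a dearomatised, fully substituted phloroglucinol. Ring A (C1–C6) has oxygen on C2, C4 and C6 and carbon on C1, C3 and C5.
2. C1 is quaternary, bearing prenyl and C1′H2 of a lavandulyl group. C3 carries the benzylic carbon C7 of the chain C7H(Ph)–C8H2–C9O2H, and C5–C6 is fused through C12(=O) and O6 to the dihydropyranone ring B (O6–C10HMe–C11HMe–C12).
3. Read from the SMILES, the stereocentres are 1S, 7S, 10R, 11S (the two methyl groups cis) and 2′S (the spatial arrangement of (R)-lavandulol).
4. They hang on four separate appendages of a flat sp2 periphery, so apart from the pair C10/C11 none lies within 1,2- or 1,3-range of another. C2′, C7 and C10/C11 must each be set on its own.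
5. C1 is the hardest centre: both alkyl groups begin with CH2, both ring neighbours are oxygenated sp2 carbons, its nearest stereocentre C2′ sits on a free rotor, and lavandulyl halides are unactivated, β-branched electrophiles, so only the prenyl group can arrive in a dearomatising step.
6. The fragile points are the cis C10/C11 relation (kinetic: C11 epimerises by enolisation and ring B opens by retro-oxa-Michael reaction under base), the three alkenes (which add an acidic enol or a phenol under acid), and the enol/acid pair itself.
7. The feature that makes the key step possible is that C9 stands at the right distance from O4 to close ring C (C3–C7–C8–C9–O4–C4). With C2 written as an enol ether, ring A then becomes the benzene ring of a 4-phenyl-3,4-dihydrocoumarin in which O2 is both peri to C7 and attached next to C1.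
8. A group on O2 is therefore forced by the pseudo-axial phenyl group on C7 to one face of ring A, and can be handed from there to C1 by a [3,3] shift.

## Retrosynthesis

**21 ⇒ 20 (C9–O4 closed).**
- The acid is closed onto the enol oxygen O4, not O2.
- A three-dimensional reading of the (1S,7S) pair shows that ring C on O4 places the phenyl group on the face opposite to the C1-prenyl group. Ring C on O2 would place it on the same face.
- 20 is neutral and has lost both protic groups. Its lactone is an enol ester of a vinylogous acid.
- The forward step needs only a cold, brief saponification.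

**20 ⇒ 19 (C1–CH2 of the prenyl group cut, O2–CMe2 made).**
- This is a retro-Claisen step.
- Cutting C1–C1′ instead is ruled out, because lavandulyl is neither an allyl group nor an activated electrophile.
- Cutting C1–prenyl ionically leaves C1 without any facial bias.
- The sigmatropic cut ties the migrating group to O2, the one atom that feels C7.
- One [3,3] shift inverts the allyl unit, so the ether must be the tertiary 1,1-dimethylallyl ether.
- 19 is a flat arene with one stereocentre and no quaternary carbon less than 20.
- The forward reaction must be concerted, go to C1 rather than C3, and be downhill.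

**19 ⇒ 16 + 18 (O2–C cut; 18 ⇒ 17).**
- The tertiary ether is labile, so it is made last, from the only free OH of 16.
- A method that avoids both SN2 at a tertiary carbon and strong base is needed: π-allylpalladium chemistry with the mixed carbonate 18, itself one step from 17.

**16 ⇒ 15 + 8 (C1–C1′ cut).**
- The acid-sensitive lavandulyl group enters after all Lewis- and Brønsted-acidic steps, as a nucleophile, at the single remaining ring position, which 15 marks with iodine.
- This avoids C-alkylation of a phenoxide with an unactivated halide.
- It also avoids an aryl ketone route through an epimerisable α-stereocentre.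
- The forward step is an sp2–sp3 Negishi coupling that must tolerate OH, lactone and ketone.

**8 ⇒ 7 ⇒ 6 ⇒ 5 ⇒ 3 + 4; 3 ⇒ 1 + 2 (C2′–C3′ cut).**
- The only stereocentre of the side chain is α to a carboxyl-level carbon in 5.
- Deconjugative auxiliary alkylation of the senecioyl imide 3 with prenyl bromide 4 makes C2′ and the isopropenyl group in one event from C5 building blocks.

**15 ⇒ 14 ⇒ 12 + 13 (C7–Ph cut).**
- C7 is the β-carbon of a coumarin.
- Adding phenyl to the flat coumarin 12 under ligand control sets C7 after the harsh acylation. This is preferable to exposing a benzylic stereocentre on a phloroglucinol ring to AlCl3.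
- The precursor is planar at ring C.

**12 ⇒ 11 ⇒ 9 + 10 (O6–C10 cut, then C5–C12 cut).**
- Ring B is opened to the o-hydroxyaryl tigloyl ketone 11.
- The catalysed oxa-Michael closure is one of the few reactions that give the cis isomer directly.
- Building the lactone before the acyl group fixes ring C on O4. The acyl group then enters next to the lactone oxygen and leaves O6 as the only oxygen able to close ring B.
- 9 and 10 are purchased.

## Roads not taken

**Alternative 1: the obvious cut.**
- Cut: C1–prenyl as an enolate alkylation.
- Forward key step: the open-chain aromatic ester A1 is treated with base and prenyl bromide 4, followed by ester hydrolysis.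
- In A1 nothing differentiates the faces of ring A at C1. C7 rotates freely, C2′ is on a rotor, and the C10 methyl group is equatorial and four bonds away, so a mixture of C1 epimers is expected.
- Three oxygens compete with carbon for the electrophile.
- The excess strong base needed for C-selectivity acts on C11 and on ring B.
- The chosen plan uses the same atoms but makes the transfer intramolecular, neutral and face-defined, and needs no ester protecting group.

**Alternative 2: flank differentiation.**
- Cut: C3–C7.
- C1 is stereogenic only because its two ring flanks differ. One could therefore build the trione A2, which has no stereocentre at C1, and desymmetrise it.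
- Forward key step: a chiral isothiourea-catalysed Michael addition–lactonisation with a cinnamoyl donor gives A3, setting C7 and C1 together.
- The catalyst should control C7. The choice between C3 and C5 rests only on prenyl versus lavandulyl, which differ from the third atom outward on opposite faces, so C1 control is not defensible.
- A2 itself requires lavandulylation of a trione or a malonate-based ring synthesis.
- Ring B would have to be closed cis on a strongly acidic enol, where the addition is more reversible.

**Alternative 3: para-Claisen/Cope relay.**
- Cut: C1–prenyl, with transfer from O4.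
- The primary prenyl ether A4 (ring C on O2) is easy to make. Two suprafacial [3,3] shifts via C3 or C5 would deliver a normal prenyl group to C1.
- With 7S, ring C on O2 places the phenyl group on the face that must receive the prenyl group. The axial C11 methyl group shields the same face at C5.
- Both relay stations therefore steer to the wrong face, towards the C1 epimer A5.
- The first shift would also have to join a CMe2 terminus to a fully substituted ring carbon.
- The chosen ortho shift from O2 needs one step, joins a CH2 terminus, and has the correct sense.

Key step: step 13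

Assumption: the C2-keto/C4-enol form of the SMILES is taken as one of the rapidly equilibrating tautomers of the same compound. Atom labels in the text (C1–C12, O2, O4, O6, C1′, C2′) are those defined above, while locants inside compound names follow the ring system named. Enantiopure (R)-lavandulol is not assumed to be purchasable.

## Route

Step 1
Reactants: 1 (R)-4-benzyl-1,3-oxazolidin-2-one; 2 3-methylbut-2-enoyl chloride
Product: 3 (R)-4-benzyl-3-(3-methylbut-2-enoyl)-1,3-oxazolidin-2-one
Conditions: n-BuLi, THF, −78 °C; then 2, −78 → 0 °C
Reagents that add atoms: none
Why: N-Acylation of the lithiated Evans oxazolidinone with an acid chloride; no stereocentre is formed and the auxiliary centre is not touched.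

Step 2
Reactants: 3; 4 prenyl bromide (1-bromo-3-methylbut-2-ene)
Product: 5 (R)-4-benzyl-3-[(2R)-5-methyl-2-(prop-1-en-2-yl)hex-4-enoyl]-1,3-oxazolidin-2-one
Conditions: NaHMDS, THF, −78 °C; then 4, −78 → −40 °C
Reagents that add atoms: none
Why: Evans alkylation in the deconjugative mode: γ-deprotonation of the s-cis enoyl imide gives the chelated Z(O)-dienolate, which attacks the allylic bromide through Cα by SN2 on the face away from the benzyl group. This sets C2′ (R in 5) and moves the alkene out of conjugation, so the isopropenyl group forms in the same event.

Step 3
Reactants: 5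
Product: 6 (R)-lavandulol, (2R)-5-methyl-2-(prop-1-en-2-yl)hex-4-en-1-ol
Conditions: LiBH4, MeOH (1 equiv), Et2O, 0 °C
Reagents that add atoms: none
Why: Reductive removal of the auxiliary; hydride attacks the exocyclic imide carbonyl, and the weakly basic medium should leave the α-stereocentre and the β,γ-alkene in place. Auxiliary 1 is recovered.

Step 4
Reactants: 6
Product: 7 (R)-lavandulyl iodide, (3R)-3-(iodomethyl)-2,6-dimethylhepta-1,5-diene
Conditions: I2, PPh3, imidazole, CH2Cl2, 0 °C → rt
Reagents that add atoms: iodine, II
Why: Appel-type iodination, SN2 at the primary carbon C1′; C2′ is not involved and the neutral conditions spare both alkenes.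

Step 5
Reactants: 7
Product: 8 (R)-lavandulylzinc iodide (titrated THF solution)
Conditions: Zn dust (activated), LiCl, THF, 25–35 °C
Reagents that add atoms: zinc, [Zn]
Why: LiCl-assisted direct insertion of zinc into a primary alkyl iodide; C2′ is β to the metal and keeps its configuration.

Step 6
Reactants: 9 5,7-dihydroxycoumarin; 10 tigloyl chloride, (E)-2-methylbut-2-enoyl chloride
Product: 11 5,7-dihydroxy-8-[(E)-2-methylbut-2-enoyl]-2H-chromen-2-one
Conditions: AlCl3, PhNO2–(CH2Cl)2, rt → 60 °C; cold 1 M HCl
Reagents that add atoms: none
Why: Friedel–Crafts acylation forms C5–C12; by analogy with 4-substituted 5,7-dihydroxycoumarins, coumarin C8 (para to 5-OH, ortho to 7-OH) should be preferred to C6, which lies between two aluminium phenoxides. The aluminium chelate of the product ties up O6 and should hold back ring closure until the cold quench.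

Step 7
Reactants: 11
Product: 12 (8R,9S)-5-hydroxy-8,9-dimethyl-8,9-dihydro-2H,10H-pyrano[2,3-f]chromene-2,10-dione (cis ring B)
Conditions: (−)-quinine (20 mol %), PhCl, rt
Reagents that add atoms: none
Why: Cinchona-alkaloid-catalysed intramolecular oxa-Michael addition (6-endo-trig) of O6–H to the tigloyl group; the lactone oxygen blocks the other flank, so only O6 can close. C10 is set by face-selective O–C bond formation in the chiral ion pair and C11 by kinetic protonation of the resulting enol, which gives the cis isomer with closely related 7-hydroxy-8-tigloylcoumarins. The sense (10R,11S) is assigned by that analogy, and quinidine is at hand for the opposite sense.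

Step 8
Reactants: 12; 13 phenylboronic acid
Product: 14 (4S,8R,9S)-5-hydroxy-8,9-dimethyl-4-phenyl-3,4,8,9-tetrahydro-2H,10H-pyrano[2,3-f]chromene-2,10-dione
Conditions: Rh(acac)(C2H4)2 (cat.), (S)-SEGPHOS (cat.), excess 13, dioxane–H2O 10:1, 60 °C
Reagents that add atoms: none
Why: Hayashi–Miyaura asymmetric 1,4-addition: phenylrhodium(I) adds to the coumarin β-carbon C7 and the oxa-π-allylrhodium is protonated by water. The ligand chooses the face (7S, by analogy with simple coumarins and the antipodal ligand), while saturated ketone and phenol are inert and no base is present that could touch C11.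

Step 9
Reactants: 14
Product: 15 (4S,8R,9S)-5-hydroxy-6-iodo-8,9-dimethyl-4-phenyl-3,4,8,9-tetrahydro-2H,10H-pyrano[2,3-f]chromene-2,10-dione
Conditions: NIS, MeCN, 0 °C, dark
Reagents that add atoms: N-iodosuccinimide, O=C1CCC(=O)N1I
Why: Electrophilic aromatic iodination at C1, the only free position of ring A and activated by three oxygens; the phenyl ring cannot compete and the medium is neutral.

Step 10
Reactants: 15; 8
Product: 16 (4S,8R,9S)-5-hydroxy-8,9-dimethyl-6-[(2S)-5-methyl-2-(prop-1-en-2-yl)hex-4-en-1-yl]-4-phenyl-3,4,8,9-tetrahydro-2H,10H-pyrano[2,3-f]chromene-2,10-dione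
Conditions: Pd(OAc)2 (cat.), SPhos (cat.), THF, slow addition of 8, 25 °C
Reagents that add atoms: none
Why: Negishi sp2–sp3 coupling forms C1–C1′; bulky biarylphosphine catalysts couple primary alkylzinc halides faster than these are protonated by a phenol and faster than β-hydride elimination, and lactone and ketone are inert to RZnI. C2′ is carried over unchanged (its descriptor becomes S only through the change of priorities).

Step 11
Reactants: 17 2-methylbut-3-en-2-ol
Product: 18 tert-butyl 2-methylbut-3-en-2-yl carbonate
Conditions: n-BuLi, THF, −78 °C; Boc2O, −78 °C → rt
Reagents that add atoms: di-tert-butyl dicarbonate, CC(C)(C)OC(=O)OC(=O)OC(C)(C)C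
Why: Acylation of a tertiary lithium alkoxide with Boc2O, a standard preparation of mixed allylic carbonates.

Step 12
Reactants: 16; 18
Product: 19 (4S,8R,9S)-8,9-dimethyl-5-[(2-methylbut-3-en-2-yl)oxy]-6-[(2S)-5-methyl-2-(prop-1-en-2-yl)hex-4-en-1-yl]-4-phenyl-3,4,8,9-tetrahydro-2H,10H-pyrano[2,3-f]chromene-2,10-dione
Conditions: Pd(PPh3)4 (cat.), excess 18, THF, 0–5 °C; rapid filtration through neutral alumina, kept cold
Reagents that add atoms: none
Why: Tsuji–Trost O-allylation: ionisation of 18 gives the 1,1-dimethylallyl-palladium cation, CO2 and tert-butoxide, which only deprotonates O2–H, and phenoxides attack the more substituted terminus under kinetic control at low temperature. The tert-butyl carbonate is chosen so that no nucleophilic alkoxide opens ring C. The lactone cannot migrate to O2, since the tetrahedral intermediate would be a bicyclo[2.2.2]octane with the planar C3 as bridgehead.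

Step 13
Reactants: 19
Product: 20 (4S,6S,8R,9S)-8,9-dimethyl-6-(3-methylbut-2-en-1-yl)-6-[(2S)-5-methyl-2-(prop-1-en-2-yl)hex-4-en-1-yl]-4-phenyl-3,4,8,9-tetrahydro-2H,10H-pyrano[2,3-f]chromene-2,5,10(6H)-trione
Conditions: PhMe (dilute), BHT (cat.), base-washed glass, 80–100 °C
Reagents that add atoms: none
Why: Aromatic Claisen rearrangement run as a dearomatisation: a concerted, suprafacial [3,3] shift through a six-centre transition state breaks O2–CMe2 and joins the CH2 terminus to C1, so the group arrives as a normal prenyl group and C2 becomes the ketone. The closest known reaction type is the ortho-Claisen shift of aryl 1,1-dimethylallyl ethers onto a substituted ortho carbon, which stops at the cyclohexa-2,4-dienone because no hydrogen can be lost. No ring is closed; ring A passes from arene to dienone and ring C from aryl ester to activated enol ester. The one new stereocentre, C1, is controlled by C7: to avoid the peri substituent on O2 the phenyl group stands pseudo-axial on the lower face, the O2–CMe2 group wedged between C7 and C1′ cannot lie in the ring plane and turns to the upper face, and the C1′–C2′ bond next to it turns down, so the down–up–down gearing of 19 is already that of 20 and the shift from the upper face gives 1S. Site selectivity is needed because both ortho carbons are substituted: C1 bears a CH2 group whereas C3 is a ring-fusion carbon bearing the branched C7, and a shift to C3 can revert while the C1 product is the less strained sink. The step should be downhill because a phloroglucinol ring has little resonance energy to lose, the dienone is stabilised as a doubly vinylogous ester, and a crowded tertiary ether is exchanged for a C–C bond and a trisubstituted alkene. It must stay concerted, so apolar solvent, acid-free glass and the prior removal of palladium are used to suppress ionisation to a prenyl cation/phenoxide pair, which would erase the facial memory. The neutral medium leaves C7, C10, C11 and C2′ untouched, and the temperature is far below that of a Cope shift in the lavandulyl 1,5-diene.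

Step 14
Reactants: 20
Product: 21 target, (3S)-3-[(2R,3S,8S)-5-hydroxy-2,3-dimethyl-8-(3-methylbut-2-en-1-yl)-8-[(2S)-5-methyl-2-(prop-1-en-2-yl)hex-4-en-1-yl]-4,7-dioxo-3,4,7,8-tetrahydro-2H-chromen-6-yl]-3-phenylpropanoic acid
Conditions: LiOH (2.2 equiv), THF–H2O, 0 °C, short; then cold 0.5 M HCl to pH 3
Reagents that add atoms: lithium hydroxide, [Li+].[OH-]
Why: Saponification of an enol ester of a vinylogous acid, which is an acyl donor far more reactive than an alkyl or aryl ester, so it should open within minutes in the cold. The ring A enolate set free is delocalised over O2, O4 and C12=O, which lowers the acidity of C11–H and should protect the cis ring B from epimerisation and retro-oxa-Michael opening. The brief mild acidification spares the alkenes.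

## Compound list

1 | (R)-4-benzyl-1,3-oxazolidin-2-one | O=C1N[C@H](Cc2ccccc2)CO1 | starting material
2 | 3-methylbut-2-enoyl chloride | CC(C)=CC(=O)Cl | starting material
3 | (R)-4-benzyl-3-(3-methylbut-2-enoyl)-1,3-oxazolidin-2-one | CC(C)=CC(=O)N1[C@H](Cc2ccccc2)COC1=O | intermediate
4 | prenyl bromide | CC(C)=CCBr | starting material
5 | (R)-4-benzyl-3-[(2R)-5-methyl-2-(prop-1-en-2-yl)hex-4-enoyl]-1,3-oxazolidin-2-one | C=C(C)[C@@H](CC=C(C)C)C(=O)N1[C@H](Cc2ccccc2)COC1=O | intermediate
6 | (R)-lavandulol | C=C(C)[C@@H](CC=C(C)C)CO | intermediate
7 | (R)-lavandulyl iodide | C=C(C)[C@@H](CC=C(C)C)CI | intermediate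
8 | (R)-lavandulylzinc iodide | C=C(C)[C@@H](CC=C(C)C)C[Zn]I | intermediate
9 | 5,7-dihydroxycoumarin | O=c1ccc2c(O)cc(O)cc2o1 | starting material
10 | tigloyl chloride | C/C=C(\C)C(=O)Cl | starting material
11 | 5,7-dihydroxy-8-[(E)-2-methylbut-2-enoyl]-2H-chromen-2-one | O=c1ccc2c(O)cc(O)c(C(=O)/C(C)=C/C)c2o1 | intermediate
12 | (8R,9S)-5-hydroxy-8,9-dimethyl-8,9-dihydro-2H,10H-pyrano[2,3-f]chromene-2,10-dione | O=C1C=Cc2c(O)cc3O[C@H](C)[C@H](C)C(=O)c3c2O1 | intermediate
13 | phenylboronic acid | OB(O)c1ccccc1 | starting material
14 | (4S,8R,9S)-5-hydroxy-8,9-dimethyl-4-phenyl-3,4,8,9-tetrahydro-2H,10H-pyrano[2,3-f]chromene-2,10-dione | O=C1C[C@@H](c4ccccc4)c2c(O)cc3O[C@H](C)[C@H](C)C(=O)c3c2O1 | intermediate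
15 | 6-iodo derivative of 14 | O=C1C[C@@H](c4ccccc4)c2c(O)c(I)c3O[C@H](C)[C@H](C)C(=O)c3c2O1 | intermediate
16 | 6-[(2S)-lavandulyl] phenol | O=C1C[C@@H](c4ccccc4)c2c(O)c(C[C@H](CC=C(C)C)C(C)=C)c3O[C@H](C)[C@H](C)C(=O)c3c2O1 | intermediate
17 | 2-methylbut-3-en-2-ol | C=CC(C)(C)O | starting material
18 | tert-butyl 2-methylbut-3-en-2-yl carbonate | C=CC(C)(C)OC(=O)OC(C)(C)C | intermediate
19 | 5-O-(1,1-dimethylallyl) ether of 16 | O=C1C[C@@H](c4ccccc4)c2c(OC(C)(C)C=C)c(C[C@H](CC=C(C)C)C(C)=C)c3O[C@H](C)[C@H](C)C(=O)c3c2O1 | intermediate
20 | dearomatised enol lactone (1S) | C=C(C)[C@@H](CC=C(C)C)C[C@]1(CC=C(C)C)C(=O)C2=C(OC(=O)C[C@H]2c3ccccc3)C4=C1O[C@H](C)[C@H](C)C4=O | intermediate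
21 | CNP0150579.2 | C=C(C)[C@@H](CC=C(C)C)C[C@]1(CC=C(C)C)C(=O)C([C@@H](CC(=O)O)c2ccccc2)=C(O)C2=C1O[C@H](C)[C@H](C)C2=O | target

## Step count and least certain steps

Total steps: 14. Longest linear sequence: 9 (steps 1–5, 10, 12, 13, 14). The aromatic branch counts 8 (steps 6–10, 12–14).

**Step 13 (key step).**
- Facial control may be lost in three ways: C–O heterolysis may run ahead of C–C bond formation (ion-pair recombination on either face, or loss of isoprene); ring C may populate the conformer with a pseudo-equatorial phenyl group at the reaction temperature; or the shift to C3 may compete.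
- The fallback replaces substrate control through a sigmatropic shift by ligand control in an intermolecular reaction. It sets out from 16 and comes back at 20.
- It is a palladium-catalysed asymmetric dearomative allylic alkylation with tert-butyl prenyl carbonate and a C2-symmetric DACH-derived bisphosphine.
- Both ligand antipodes can be tested against the substrate bias.
- The C1 epimers are diastereomers and can be separated.
- No new compound arises.

**Step 12.**
- Attack of the doubly flanked O2 on the tertiary allyl terminus may be slow. Palladium-mediated isomerisation to the linear ether, or direct and face-unselective C-allylation, could then take over.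
- The fallback changes the electrophile to a linear, sterically undemanding copper allenylidene. It sets out from 16 and comes back at 19.
- 16 is treated with 3-chloro-3-methylbut-1-yne, CuCl2 (cat.) and DBU in MeCN at 0 °C to give the 1,1-dimethylpropargyl ether F1.
- Semi-hydrogenation of F1 over Lindlar catalyst, selective for the alkyne, returns to 19.

**Step 8.**
- The two oxygen donors conjugated with C7 lower the electrophilicity of the coumarin, so carbometalation may be slower than protodeboronation.
- Hot water could also open ring C and allow it to reclose on O2.
- The fallback makes the C7–H bond instead of the C7–Ph bond. It sets out from tigloyl chloride 10 and comes back at 14.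
- 10 acylates purchased 5,7-dihydroxy-4-phenylcoumarin F2 at C8 (the series with the closest precedent for this regiochemistry) to give the 8-tigloyl compound F3.
- Quinine-catalysed closure gives the cis-chromanone coumarin F4.
- Copper hydride asymmetric 1,4-reduction (Cu(OAc)2, DTBM-SEGPHOS, PMHS, t-BuOH, anhydrous) then leads to 14.
- Concurrent reduction at C12 would call for a re-oxidation.

**Step 10.**
- The zinc reagent may be protonated by the free phenol.
- Turnover at the doubly ortho-substituted iodide may be slow.
- β-Hydride elimination with chain walking would waste the chiral fragment.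
- The fallback avoids any preformed organometallic. It sets out from 15 and iodide 7 and comes back at 16.
- It is a nickel-catalysed reductive cross-electrophile coupling (NiBr2·glyme, dtbbpy, Zn, DMA), which tolerates OH groups.
- No new compound arises.

**Step 6.**
- Acylation at C6 may compete with C8.
- The Lewis acid may trigger uncatalysed closure of ring B, which would destroy the chance to set C10/C11 by catalysis.
- The fallback delivers the acyl group intramolecularly. It sets out from 9 and 10 and comes back at 11.
- Selective O-acylation of the more acidic 7-OH (Et3N, CH2Cl2, 0 °C) gives the 7-tiglate F5.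
- A Fries rearrangement of F5 (TiCl4, CH2Cl2, 0 °C → rt) follows, which in 7-acyloxycoumarins goes to C8 because of the higher π-bond order of C7–C8.

## Further compounds

F0 | step 13 | none | none
F1 | step 12 | 5-O-(1,1-dimethylpropargyl) ether of 16 | O=C1C[C@@H](c4ccccc4)c2c(OC(C)(C)C#C)c(C[C@H](CC=C(C)C)C(C)=C)c3O[C@H](C)[C@H](C)C(=O)c3c2O1
F2 | step 8 | 5,7-dihydroxy-4-phenylcoumarin (purchased) | O=c1cc(-c2ccccc2)c2c(O)cc(O)cc2o1
F3 | step 8 | 5,7-dihydroxy-8-[(E)-2-methylbut-2-enoyl]-4-phenyl-2H-chromen-2-one | O=c1cc(-c2ccccc2)c2c(O)cc(O)c(C(=O)/C(C)=C/C)c2o1
F4 | step 8 | (8R,9S)-5-hydroxy-8,9-dimethyl-4-phenyl-8,9-dihydro-2H,10H-pyrano[2,3-f]chromene-2,10-dione | O=C1C=C(c4ccccc4)c2c(O)cc3O[C@H](C)[C@H](C)C(=O)c3c2O1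
F0 | step 10 | none | none
F5 | step 6 | 5-hydroxy-2-oxo-2H-chromen-7-yl (E)-2-methylbut-2-enoate | O=c1ccc2c(O)cc(OC(=O)/C(C)=C/C)cc2o1
A1 | alternative 1 | methyl (3S)-3-[(2R,3S)-5,7-dihydroxy-2,3-dimethyl-8-[(2S)-lavandulyl]-4-oxochroman-6-yl]-3-phenylpropanoate | COC(=O)C[C@@H](c1ccccc1)c2c(O)c(C[C@H](CC=C(C)C)C(C)=C)c3O[C@H](C)[C@H](C)C(=O)c3c2O
A2 | alternative 2 | 2-[(2S)-lavandulyl]-2-prenylcyclohexane-1,3,5-trione | C=C(C)[C@@H](CC=C(C)C)CC1(CC=C(C)C)C(=O)CC(=O)CC1=O
A3 | alternative 2 | desymmetrised enol lactone lacking ring B | C=C(C)[C@@H](CC=C(C)C)C[C@]1(CC=C(C)C)C(=O)C2=C(OC(=O)C[C@H]2c3ccccc3)C=C1O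
A4 | alternative 3 | O4-prenyl ether of the isomer with ring C closed on O2 | O=C1C[C@@H](c4ccccc4)c2c(OCC=C(C)C)c3C(=O)[C@@H](C)[C@@H](C)Oc3c(C[C@H](CC=C(C)C)C(C)=C)c2O1
A5 | alternative 3 | cross-conjugated dienone lactone, C1 epimer | C=C(C)[C@@H](CC=C(C)C)C[C@@]1(CC=C(C)C)C2=C([C@H](c3ccccc3)CC(=O)O2)C(=O)C4=C1O[C@H](C)[C@H](C)C4=O
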